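Two questions are put on this flask, and both must be answered before it runs.

common to all: free catalyst 12 mM; impurity 4.1 mM

| flask | left-handed substrate | right-handed substrate | solid reagent | remark |
|---|---|---|---|---|
| Sunday's | 0.12 M | 0.12 M | 0.50 M | run made earlier |
| Friday's | 0.50 M | 0.50 M | 0.50 M | run made earlier |
| flask | 0.25 M | 0.25 M | 0.500 M |  |

| run | time / min | left-handed product / % | left-handed substrate / % |
|---|---|---|---|
| Sunday's | 0.500 | 13 | 36 |
| Sunday's | 1.00 | 28 | 23 |
| Sunday's | 2.00 | 42 | 7 |
| Sunday's | 3.00 | 48 | 4 |
| Sunday's | 6.00 | 52 | 1 |
| Friday's | 0.500 | 9 | 40 |
| Friday's | 1.50 | 31 | 17 |
| Friday's | 3.00 | 41 | 8 |
| Friday's | 5.00 | 44 | 4 |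
| Friday's | 6.00 | 43 | 5 |

(standard deviation of a reading: 1.5 percentage points)

- free catalyst is single-handed; left-handed substrate and right-handed substrate are mirror images of each other, charged as a racemate, each of them at the stated concentration
- solid reagent is a solid; its amount is given per volume of the solution
- the earlier runs were read with a standard deviation of 1.5 percentage points
- at the start none of the solid reagent is in solution
- no earlier run changes the charge of free catalyst; that part of a forecast is a guess

* apparent order in free catalyst when 30% of the left-handed substrate and right-handed substrate together are converted (percent change of the rate of making left-handed product for one percent more free catalyst charged)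
* factor on the rate of making left-handed product when 30% of the left-handed substrate and right-handed substrate together are converted if free catalyst is charged twice over

Which concentration carries the order in catalyst? My answer is not the charge. It is the working catalyst, c(free catalyst) minus c(impurity), here 7.90 mM, which is less than the 12 mM charged.

On what grounds? It is a guess, since Sunday's and Friday's runs have the same charge of free catalyst. I assume the impurity takes catalyst one for one.

What order follows? A rate proportional to the working catalyst has order c(free catalyst) over the working catalyst, 1.52. A double charge then multiplies the rate by 2.52.

Is the rate proportional to it? That is the weak spot. Friday's substrate charge is 4.17 times Sunday's. Sunday's rate reading, taken between its first two readings, is 0.0720 M/min. Friday's, taken the same way, is 0.220 M/min. That is 3.06 times Sunday's, so the rate reading grew less than the charge. Something besides catalyst and substrate may enter the rate, so I expect the flask to fall below my order.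

And the forecast? It calls the flask “mostly chemical but partly supply-limited” and gives order 1.2 and factor 1.9. Its order is lower than mine.

The flask gives order 1.2 and factor 1.87.

    free catalyst + impurity → spent catalyst (k = 12.0 /M/s)
    solid reagent ⇌ partner, rate k2*(cs2 - [partner]) while solid is left; crystals form when [partner] > cs2 (solubility = 0.190 M, k = 0.0550 /s)
    partner + free catalyst + right-handed substrate → free catalyst + right-handed product (k = 0.330 /M²/s)
    partner + free catalyst + left-handed substrate → free catalyst + left-handed product (k = 13.0 /M²/s)

In the flask at 0.800 min, free catalyst stands at 66.1% of its charge and spent catalyst at 33.9%, with impurity at 0.698% of its own charge. The working catalyst is 65.8% of the charge. The flask's order is 0.768 of 1.52. Its rate of 0.0977 M/min at 1.20 min, divided by the working catalyst, is 12.4 /min. Friday's run has the same working catalyst, 7.90 mM, and its rate reading divided by that is 27.8 /min.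

(The numbers in the tables are calculated on assumed constants, and the scatter is random.)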